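**Plan**
- Retrosynthesis first cuts the two ArCH2–C bonds of the methylene bridges (Mannich / ortho-quinone methide couplings), giving the chiral acetyl trione 11, butanoylphloroglucinol 14 and chromene 18.
- The trione ring of 11 is then cut at two ring C–C bonds: quaternary carbon to the enol carbon next to the acetyl-bearing carbon, and the ring CH to the enol carbon on the other side of the quaternary carbon.
- Enabling feature: the quaternary carbon sits between two ring carbonyls, and the acetyl C=O plus the adjacent ring C=O form a 1,3-diketone that can be carried as a 3,5-dimethylisoxazole. Its 4-carbonyl is the electrophile and its 5-methyl the latent nucleophilic ring CH; the two-carbon partner is a geranylated propanoate.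
- Forward: geranylation, silyl ketene acetal, one-flask acylation/Claisen annulation (ring formed), isoxazole unmasking; separately acylphloroglucinol, regiodefined chromene, first bridge; the chiral trione is joined last.
- Stereochemistry: the (E)-olefin comes from geranyl bromide; the only stereocentre is set in the annulation by a planar-chiral acyl-transfer catalyst and is quaternary thereafter.

Key step: step 4

Remark on the chemistry: the β-triketone units are tautomeric; 11 and 23 are drawn in the enol form of the given structure, and CIP descriptors refer to the drawn forms (the spatial arrangement at the quaternary carbon is the same in 8, 9, 10, 11 and 23).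

**Step 1**
Reactants: 1 methyl propanoate; 2 geranyl bromide
Product: 3 methyl (4E)-2,5,9-trimethyldeca-4,8-dienoate (racemic)
Conditions: LiN(i-Pr)2, THF, −78 °C; then 2, −78 → 0 °C
Reagents that add atoms: none
Why: α-Alkylation of an ester lithium enolate with a primary allylic bromide (SN2) should keep the (E)-olefin, and the racemic α-centre is immaterial because it is planarised in step 2.

**Step 2**
Reactants: 3 methyl (4E)-2,5,9-trimethyldeca-4,8-dienoate
Product: 4 (4E)-1-methoxy-2,5,9-trimethyl-1-(trimethylsilyloxy)deca-1,4,8-triene (both 1-ene isomers)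
Conditions: LiN(i-Pr)2, THF, −78 °C; Me3SiCl, −78 °C → rt; pentane, filtration, distillation
Reagents that add atoms: chlorotrimethylsilane, C[Si](C)(C)Cl
Why: O-Silylation of the lithium enolate of an α,α-disubstituted ester (silyl ketene acetal formation) is standard, and the isomer mixture is acceptable because both isomers present the same prochiral α-carbon.

**Step 3**
Reactants: 5 3,5-dimethyl-1,2-oxazole-4-carboxylic acid; 6 3,5-dimethyl-1,2-oxazole-4-carbonyl chloride
Product: 7 3,5-dimethyl-1,2-oxazole-4-carboxylic anhydride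
Conditions: Et3N (1.1 equiv), CH2Cl2, 0 °C → rt; Et2O, filtration, concentration
Reagents that add atoms: none
Why: Nucleophilic acyl substitution of acid chloride 6 by the triethylammonium carboxylate of 5 gives the symmetric anhydride, the acyl-donor form needed by the acyl-transfer catalyst; the acid 5 released in step 4 can be recycled here.

**Step 4**
Reactants: 4 silyl ketene acetal (1.2 equiv); 7 3,5-dimethyl-1,2-oxazole-4-carboxylic anhydride
Product: 9 (5R)-5-[(2E)-3,7-dimethylocta-2,6-dien-1-yl]-3,5-dimethyl-1,2-benzoxazole-4,6(5H,7H)-dione, via β-keto ester 8 (not isolated)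
Conditions: (a) Fe(η5-C5Ph5)(η5-C12H13N2) [planar-chiral 4-(pyrrolidin-1-yl)pyrindinyl iron complex, one antipode, 5 mol%], Et2O/CH2Cl2, rt; (b) same flask, THF, LiN(SiMe3)2 (3 equiv), −78 → 0 °C; AcOH
Reagents that add atoms: none
Why: Proposed new method: the chiral pyridine opens 7 to an N-acylpyridinium carboxylate, the carboxylate desilylates 4, and the ester enolate is C-acylated inside the chiral ion pair to give 8 (bond from the quaternary carbon to the ketone carbon); LiN(SiMe3)2 then deprotonates the isoxazole 5-methyl, vinylogously activated by the 4-keto group, and this carbanion attacks the methyl ester in a Claisen (Dieckmann-type) closure with loss of methoxide (second bond, six-membered ring). The closest known reaction types are the nucleophile-catalysed enantioselective C-acylation of silyl ketene acetals to quaternary β-keto esters and the lateral-metalation/Claisen annulation of ortho-methyl (hetero)aryl carbonyl compounds; their merger in one flask, with a dialkyl ketene acetal and a heteroaroyl donor, is the untested part. The carbocycle closes in the 6-(enolendo)-exo-trig mode. The stereocentre is fixed in the acylation by the catalyst, whose C5Ph5 deck and fused ring leave one face of the acylpyridinium open to the free enolate; the antipode that gives (S)-8 is to be assigned in a first run, and the Claisen closure does not touch this centre. The step needs C- over O-acylation and discrimination between methyl and geranyl, which rests on the catalyst pocket alone. Lateral deprotonation is secured by the substrate, because the ketone of 8 has no α-hydrogen and closure through either isoxazole methyl would give the same trione after unmasking.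

**Step 5**
Reactants: 9 (5R)-benzoxazoledione
Product: 11 (4R)-2-acetyl-4-[(2E)-3,7-dimethylocta-2,6-dien-1-yl]-3,5-dihydroxy-4-methylcyclohexa-2,5-dien-1-one, via enaminone 10 (not isolated)
Conditions: Mo(CO)6, MeCN/H2O, 80 °C; then 2 M NaOH, EtOH, 60 °C; cold 1 M HCl to pH 3
Reagents that add atoms: water, O
Why: Reductive N–O cleavage of the isoxazole with Mo(CO)6 should spare the trisubstituted olefins, and alkaline hydrolysis of the resulting vinylogous amide (isoxazole route to 2-acyl-1,3-diones) releases the acetyl trione without affecting the quaternary centre, which has no acidic hydrogen.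

**Step 6**
Reactants: 12 benzene-1,3,5-triol; 13 butanoyl chloride
Product: 14 1-(2,4,6-trihydroxyphenyl)butan-1-one
Conditions: AlCl3, PhNO2, rt → 60 °C; aq. HCl
Reagents that add atoms: none
Why: Friedel–Crafts C-acylation of phloroglucinol should stop at the mono-ketone because the first acyl group deactivates the ring.

**Step 7**
Reactants: 14 1-(2,4,6-trihydroxyphenyl)butan-1-one
Product: 15 1-[2,6-dihydroxy-4-(methoxymethoxy)phenyl]butan-1-one
Conditions: MeOCH2Cl (1.0 equiv), i-Pr2NEt, CH2Cl2, 0 °C
Reagents that add atoms: chloromethyl methyl ether, COCCl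
Why: O-Alkylation (Williamson type) with one equivalent should occur at the 4-hydroxyl, the most acidic one and the only one not hydrogen-bonded to the ketone.

**Step 8**
Reactants: 15 1-[2,6-dihydroxy-4-(methoxymethoxy)phenyl]butan-1-one; 16 3-methylbut-2-enal
Product: 17 1-[7-hydroxy-5-(methoxymethoxy)-2,2-dimethyl-2H-chromen-8-yl]butan-1-one
Conditions: ethylenediammonium diacetate (10 mol%), toluene, 110 °C
Reagents that add atoms: none
Why: Knoevenagel-type condensation of the phenol with the enal and oxa-6π electrocyclisation (chromenylation) give the 2,2-dimethylchromene, and with the 4-oxygen blocked the pyran can only close onto a hydroxyl ortho to the butanoyl group, which fixes the 8-acyl pattern.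

**Step 9**
Reactants: 17 1-[7-hydroxy-5-(methoxymethoxy)-2,2-dimethyl-2H-chromen-8-yl]butan-1-one
Product: 18 1-(5,7-dihydroxy-2,2-dimethyl-2H-chromen-8-yl)butan-1-one
Conditions: 3 M HCl (aq), MeOH, 40 °C
Reagents that add atoms: none
Why: Acid-catalysed acetal exchange removes the methoxymethyl ether under conditions that a 2,2-dimethylchromene and an aryl ketone should tolerate.

**Step 10**
Reactants: 18 1-(5,7-dihydroxy-2,2-dimethyl-2H-chromen-8-yl)butan-1-one; 19 N,N-dimethylmethaniminium iodide, [CH2=NMe2]I (1.0 equiv); 14 1-(2,4,6-trihydroxyphenyl)butan-1-one (3 equiv)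
Product: 21 1-{3-[(8-butanoyl-5,7-dihydroxy-2,2-dimethyl-2H-chromen-6-yl)methyl]-2,4,6-trihydroxyphenyl}butan-1-one, via Mannich base 20 (not isolated)
Conditions: 19, MeCN, 0 °C → rt; then 14, Et3N, 1,4-dioxane, 80 °C
Reagents that add atoms: none
Why: Mannich aminomethylation at the only free aromatic CH of 18, then thermal loss of dimethylamine to an ortho-quinone methide that 14 traps in a Friedel–Crafts-type conjugate addition, with 14 in excess so that only one of its two equivalent positions reacts.

**Step 11**
Reactants: 21 methylene-bridged dimer; 19 N,N-dimethylmethaniminium iodide (1.0 equiv); 11 (4R)-acetyl trione (1.0 equiv)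
Product: 23 (4R)-2-acetyl-6-({3-butanoyl-5-[(8-butanoyl-5,7-dihydroxy-2,2-dimethyl-2H-chromen-6-yl)methyl]-2,4,6-trihydroxyphenyl}methyl)-4-[(2E)-3,7-dimethylocta-2,6-dien-1-yl]-3,5-dihydroxy-4-methylcyclohexa-2,5-dien-1-one, via Mannich base 22 (not isolated)
Conditions: 19, MeCN, 0 °C → rt; then 11, Et3N, 50 °C
Reagents that add atoms: none
Why: The same Mannich / ortho-quinone methide sequence on the last free aromatic CH of 21, with the acidic trione 11 adding through its only ring CH (Michael addition of a cyclic β-triketone), should form the second bridge under mild conditions that leave the quaternary centre untouched.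

**Compound list**
1 | methyl propanoate | CCC(=O)OC | starting material
2 | geranyl bromide, (2E)-1-bromo-3,7-dimethylocta-2,6-diene | BrC/C=C(\C)CCC=C(C)C | starting material
3 | methyl (4E)-2,5,9-trimethyldeca-4,8-dienoate (racemic) | COC(=O)C(C)C/C=C(\C)CCC=C(C)C | intermediate
4 | (4E)-1-methoxy-2,5,9-trimethyl-1-(trimethylsilyloxy)deca-1,4,8-triene (both 1-ene isomers) | COC(O[Si](C)(C)C)=C(C)C/C=C(\C)CCC=C(C)C | intermediate
5 | 3,5-dimethyl-1,2-oxazole-4-carboxylic acid | Cc1noc(C)c1C(=O)O | starting material
6 | 3,5-dimethyl-1,2-oxazole-4-carbonyl chloride | Cc1noc(C)c1C(=O)Cl | starting material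
7 | 3,5-dimethyl-1,2-oxazole-4-carboxylic anhydride | Cc1noc(C)c1C(=O)OC(=O)c1c(C)noc1C | intermediate
8 | methyl (2S,4E)-2-[(3,5-dimethyl-1,2-oxazol-4-yl)carbonyl]-2,5,9-trimethyldeca-4,8-dienoate | COC(=O)[C@@](C)(C/C=C(\C)CCC=C(C)C)C(=O)c1c(C)noc1C | intermediate
9 | (5R)-5-[(2E)-3,7-dimethylocta-2,6-dien-1-yl]-3,5-dimethyl-1,2-benzoxazole-4,6(5H,7H)-dione | Cc1noc2CC(=O)[C@@](C)(C/C=C(\C)CCC=C(C)C)C(=O)c12 | intermediate
10 | (4R)-2-(1-aminoethylidene)-4-[(2E)-3,7-dimethylocta-2,6-dien-1-yl]-4-methylcyclohexane-1,3,5-trione | CC(N)=C1C(=O)CC(=O)[C@@](C)(C/C=C(\C)CCC=C(C)C)C1=O | intermediate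
11 | (4R)-2-acetyl-4-[(2E)-3,7-dimethylocta-2,6-dien-1-yl]-3,5-dihydroxy-4-methylcyclohexa-2,5-dien-1-one | C1=C(O)[C@@](C)(C/C=C(\C)CCC=C(C)C)C(O)=C(C(C)=O)C1=O | intermediate
12 | benzene-1,3,5-triol (phloroglucinol) | Oc1cc(O)cc(O)c1 | starting material
13 | butanoyl chloride | CCCC(=O)Cl | starting material
14 | 1-(2,4,6-trihydroxyphenyl)butan-1-one | CCCC(=O)c1c(O)cc(O)cc1O | intermediate
15 | 1-[2,6-dihydroxy-4-(methoxymethoxy)phenyl]butan-1-one | CCCC(=O)c1c(O)cc(OCOC)cc1O | intermediate
16 | 3-methylbut-2-enal | CC(C)=CC=O | starting material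
17 | 1-[7-hydroxy-5-(methoxymethoxy)-2,2-dimethyl-2H-chromen-8-yl]butan-1-one | CCCC(=O)c1c(O)cc(OCOC)c2C=CC(C)(C)Oc12 | intermediate
18 | 1-(5,7-dihydroxy-2,2-dimethyl-2H-chromen-8-yl)butan-1-one | CCCC(=O)c1c(O)cc(O)c2C=CC(C)(C)Oc12 | intermediate
19 | N,N-dimethylmethaniminium iodide | C[N+](C)=C.[I-] | starting material
20 | 1-{6-[(dimethylamino)methyl]-5,7-dihydroxy-2,2-dimethyl-2H-chromen-8-yl}butan-1-one | CCCC(=O)c1c(O)c(CN(C)C)c(O)c2C=CC(C)(C)Oc12 | intermediate
21 | 1-{3-[(8-butanoyl-5,7-dihydroxy-2,2-dimethyl-2H-chromen-6-yl)methyl]-2,4,6-trihydroxyphenyl}butan-1-one | CCCC(=O)c1c(O)cc(O)c(Cc2c(O)c3c(c(C(=O)CCC)c2O)OC(C)(C)C=C3)c1O | intermediate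
22 | 1-{3-[(8-butanoyl-5,7-dihydroxy-2,2-dimethyl-2H-chromen-6-yl)methyl]-5-[(dimethylamino)methyl]-2,4,6-trihydroxyphenyl}butan-1-one | CCCC(=O)c1c(O)c(CN(C)C)c(O)c(Cc2c(O)c3c(c(C(=O)CCC)c2O)OC(C)(C)C=C3)c1O | intermediate
23 | (4R)-2-acetyl-6-({3-butanoyl-5-[(8-butanoyl-5,7-dihydroxy-2,2-dimethyl-2H-chromen-6-yl)methyl]-2,4,6-trihydroxyphenyl}methyl)-4-[(2E)-3,7-dimethylocta-2,6-dien-1-yl]-3,5-dihydroxy-4-methylcyclohexa-2,5-dien-1-one | CCCC(=O)c1c(O)c(CC2=C(O)[C@@](C)(C/C=C(\C)CCC=C(C)C)C(O)=C(C(C)=O)C2=O)c(O)c(Cc2c(O)c3c(c(C(=O)CCC)c2O)OC(C)(C)C=C3)c1O | target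

**Totals**
Total step count: 11. Longest linear sequence: 6 steps (6, 7, 8, 9, 10, 11).

**Steps most likely to fail**

Step 4 (Proposed new method). The catalyst pocket may not distinguish the methyl from the geranyl side of the enolate well enough, desilylation of a non-stabilised ketene acetal may be slow, and O-acylation may compete. The fallback sets out from 3 and comes back to the route at 11, with known chemistry. The lithium enolate of 3 (LiN(i-Pr)2, THF, −78 °C) is C-acylated with acid chloride 6 to give racemic methyl 2-[(3,5-dimethyl-1,2-oxazol-4-yl)carbonyl]-2,5,9-trimethyldeca-4,8-dienoate F1. Lateral deprotonation with LiN(SiMe3)2 and Claisen closure then give racemic 5-geranyl-3,5-dimethyl-1,2-benzoxazole-4,6(5H,7H)-dione F2, and Mo(CO)6 in wet MeCN opens the isoxazole to racemic 2-(1-aminoethylidene)-4-geranyl-4-methylcyclohexane-1,3,5-trione F3. Amine exchange with (S)-1-phenylethylamine (EtOH, 60 °C) gives 4-geranyl-4-methyl-2-{1-[(1S)-1-phenylethylamino]ethylidene}cyclohexane-1,3,5-trione as both C4 epimers F4. From this pair, (4R)-4-geranyl-4-methyl-2-{1-[(1S)-1-phenylethylamino]ethylidene}cyclohexane-1,3,5-trione F5 is separated by crystallisation or chromatography. Hydrolysis of F5 with aqueous NaOH and acidification gives 11.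

Step 11. Reversible ortho-quinone methide formation may exchange the phloroglucinol units between bridges, and 11 may be consumed as its methylene-bridged homodimer. The fallback sets out from 21 and comes back to the route at 23. Vilsmeier–Haack formylation (POCl3, DMF, 0 °C → rt, aqueous work-up) at the last free aromatic CH gives 3-butanoyl-5-[(8-butanoyl-5,7-dihydroxy-2,2-dimethyl-2H-chromen-6-yl)methyl]-2,4,6-trihydroxybenzaldehyde F6. Three-component reductive alkylation of F6 with 11 and diethyl 2,6-dimethyl-1,4-dihydropyridine-3,5-dicarboxylate (L-proline cat., CH2Cl2, rt) forms the bridge by Knoevenagel condensation and in situ hydride transfer, without amine elimination or heat, and gives 23.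

Step 8. The hydrogen-bonded phenol may condense slowly with the enal, a second annulation may occur, or the acetal may be lost at 110 °C. The fallback sets out from 15 and comes back to the route at 17. C-Prenylation of 15 with 1-bromo-3-methylbut-2-ene (aq. KOH, 0 °C) gives 1-[2,6-dihydroxy-4-(methoxymethoxy)-3-(3-methylbut-2-en-1-yl)phenyl]butan-1-one F7. Oxidative cyclisation of F7 with DDQ (toluene, 80 °C) closes the pyran onto the adjacent free hydroxyl and gives 17.

**Further compounds**
F1 | step 4 | racemic methyl 2-[(3,5-dimethyl-1,2-oxazol-4-yl)carbonyl]-2,5,9-trimethyldeca-4,8-dienoate | COC(=O)C(C)(C/C=C(\C)CCC=C(C)C)C(=O)c1c(C)noc1C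
F2 | step 4 | racemic 5-[(2E)-3,7-dimethylocta-2,6-dien-1-yl]-3,5-dimethyl-1,2-benzoxazole-4,6(5H,7H)-dione | Cc1noc2CC(=O)C(C)(C/C=C(\C)CCC=C(C)C)C(=O)c12
F3 | step 4 | racemic 2-(1-aminoethylidene)-4-[(2E)-3,7-dimethylocta-2,6-dien-1-yl]-4-methylcyclohexane-1,3,5-trione | CC(N)=C1C(=O)CC(=O)C(C)(C/C=C(\C)CCC=C(C)C)C1=O
F4 | step 4 | 4-[(2E)-3,7-dimethylocta-2,6-dien-1-yl]-4-methyl-2-{1-[(1S)-1-phenylethylamino]ethylidene}cyclohexane-1,3,5-trione (both C4 epimers) | C[C@H](NC(C)=C1C(=O)CC(=O)C(C)(C/C=C(\C)CCC=C(C)C)C1=O)c1ccccc1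
F5 | step 4 | (4R)-4-[(2E)-3,7-dimethylocta-2,6-dien-1-yl]-4-methyl-2-{1-[(1S)-1-phenylethylamino]ethylidene}cyclohexane-1,3,5-trione | C[C@H](NC(C)=C1C(=O)CC(=O)[C@@](C)(C/C=C(\C)CCC=C(C)C)C1=O)c1ccccc1
F6 | step 11 | 3-butanoyl-5-[(8-butanoyl-5,7-dihydroxy-2,2-dimethyl-2H-chromen-6-yl)methyl]-2,4,6-trihydroxybenzaldehyde | CCCC(=O)c1c(O)c(C=O)c(O)c(Cc2c(O)c3c(c(C(=O)CCC)c2O)OC(C)(C)C=C3)c1O
F7 | step 8 | 1-[2,6-dihydroxy-4-(methoxymethoxy)-3-(3-methylbut-2-en-1-yl)phenyl]butan-1-one | CCCC(=O)c1c(O)cc(OCOC)c(CC=C(C)C)c1O
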